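C8, the carbinol carbon of the ten-membered carbocycle (C1–C10), is bonded to C7. C7 is the β-carbon of the five-membered C6–O–C12 lactone, whose α-carbon C11 carries the exocyclic methylene C13. A C8 ketyl can therefore add to a C7=C11 butenolide, and a C13 acetate can then leave to create C11=C13.
Retrosynthetic cuts, in order: the oxirane C–O bonds at C1/C10, the O8–acyl bond, the ring bond C7–C8, the butenolide (C7=C11 and O6–C12), C6–C7, and C1=C10.
Forward: neryl acetate is shortened to the C1 aldehyde. A Still–Gennari olefination joins C1=C10 using a phosphonate that brings C8, C9 and C14. A vinyl addition brings C7 and an acrylate brings C11–C13. The lactone ring closes first (metathesis), the carbocycle second (SmI2), the oxirane last.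
Stereochemistry: Z C4=C5 is bought with neryl acetate and C1=C10 comes from the Z-selective olefination. C6 comes from a (−)-MIB-catalysed divinylzinc addition, and C7 and C8 are relayed from C6 in the ring closure. C1/C10 come from a Sharpless epoxidation with L-(+)-tartrate.

Key step: step 15

Remark: germacrane numbering (ring C1–C10, C11–C13 on C7, C14 on C10, C15 on C4) is applied to all intermediates. C6 keeps one spatial arrangement throughout although its CIP label changes from S (12–17) to R (18 onward). C1=C10 is ring-trans although its CIP label is Z, because C14 bears oxygen. Compounds 2, 4 and (−)-MIB are taken as commercial.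

Step 1
Reactants: 1 methyl bis(2,2,2-trifluoroethyl)phosphonoacetate; 2 tert-butyl(2-iodoethoxy)dimethylsilane
Product: 3 methyl 2-[bis(2,2,2-trifluoroethoxy)phosphoryl]-4-(tert-butyldimethylsilyloxy)butanoate (racemic)
Conditions: NaH, DMF, 0 °C to rt
Reagents that add atoms: none
Why: C-alkylation of the stabilised phosphonoacetate anion with a primary iodide is the standard way to α-substituted olefination reagents and here installs C9 and C8 next to the future C10.

Step 2
Reactants: 4 neryl acetate
Product: 5 6,7-epoxyneryl acetate (racemic at the oxirane)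
Conditions: mCPBA (1.0 equiv), CH2Cl2, 0 °C
Reagents that add atoms: mCPBA, O=C(OO)c1cccc(Cl)c1
Why: Prilezhaev epoxidation should pick the remote, more electron-rich trisubstituted alkene because the other one is deactivated by the allylic acetate.

Step 3
Reactants: 5 6,7-epoxyneryl acetate
Product: 6 (4Z)-6-acetoxy-4-methylhex-4-enal
Conditions: H5IO6, THF–Et2O, 0 °C
Reagents that add atoms: none
Why: Periodic acid fission of a trisubstituted epoxide gives the C1 aldehyde and acetone in one operation and leaves the Z-alkene and the acetate alone.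

Step 4
Reactants: 6 (4Z)-6-acetoxy-4-methylhex-4-enal; 3 phosphonate
Product: 7 methyl (2Z,6Z)-8-acetoxy-2-[2-(tert-butyldimethylsilyloxy)ethyl]-6-methylocta-2,6-dienoate
Conditions: 3, KN(SiMe3)2, 18-crown-6, THF, −78 °C; then 6
Reagents that add atoms: none
Why: In the Still–Gennari olefination the electron-poor trifluoroethyl phosphonate makes collapse of the first adduct fast, so the kinetic Z-enoate should form, with the ester carbon C14 cis to C2 and the C9 branch trans, which is the ring-trans geometry of C1=C10.

Step 5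
Reactants: 7 acetoxy dienoate
Product: 8 methyl (2Z,6Z)-2-[2-(tert-butyldimethylsilyloxy)ethyl]-8-hydroxy-6-methylocta-2,6-dienoate
Conditions: K2CO3 (cat.), MeOH, 0 °C
Reagents that add atoms: none
Why: Carbonate-catalysed methanolysis removes the primary acetate, while exchange at the methyl ester is degenerate and the silyl ether is stable.

Step 6
Reactants: 8 allylic alcohol
Product: 9 methyl (2Z,6Z)-2-[2-(tert-butyldimethylsilyloxy)ethyl]-6-methyl-8-oxoocta-2,6-dienoate
Conditions: TEMPO (10 mol %), PhI(OAc)2, CH2Cl2, 0 °C to rt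
Reagents that add atoms: none
Why: Oxoammonium (TEMPO) oxidation is the established mild way from nerol-type Z-allylic alcohols to Z-enals without Z-to-E isomerisation.

Step 7
Reactants: 9 Z-enal; 10 vinylmagnesium bromide
Product: 12 methyl (2Z,6Z,8S)-2-[2-(tert-butyldimethylsilyloxy)ethyl]-8-hydroxy-6-methyldeca-2,6,9-trienoate, via divinylzinc 11 (not isolated)
Conditions: 10, ZnCl2 (0.5 equiv), Et2O, then 1,4-dioxane, filtration; (−)-MIB (10 mol %), toluene, −20 to 0 °C, then 9; aqueous work-up
Reagents that add atoms: none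
Why: In this amino-alcohol-catalysed organozinc addition the zinc alkoxide of (−)-MIB should deliver vinyl to the Si face of the aldehyde and so set C6, while the ester is inert to the zinc reagent.

Step 8
Reactants: 12 hydroxy trienoate
Product: 13 (2Z,6Z,8S)-2-[2-(tert-butyldimethylsilyloxy)ethyl]-6-methyldeca-2,6,9-triene-1,8-diol
Conditions: i-Bu2AlH (3.5 equiv), CH2Cl2, −78 °C; aq potassium sodium tartrate
Reagents that add atoms: none
Why: i-Bu2AlH reduces the conjugated ester in 1,2-fashion to the C14 allylic alcohol without touching alkene geometry, the silyl ether or C6.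

Step 9
Reactants: 13 diol
Product: 14 (3S,4Z,8Z)-9-[(tert-butyldiphenylsilyloxy)methyl]-11-(tert-butyldimethylsilyloxy)-5-methylundeca-1,4,8-trien-3-ol
Conditions: TBDPSCl (1.05 equiv), imidazole, CH2Cl2, 0 °C
Reagents that add atoms: TBDPSCl, CC(C)(C)[Si](Cl)(c1ccccc1)c1ccccc1
Why: The bulky silyl chloride should discriminate on steric grounds between the primary C14 hydroxyl and the secondary, doubly allylic C6 hydroxyl.

Step 10
Reactants: 15 2-(bromomethyl)acrylic acid
Product: 16 2-(acetoxymethyl)acrylic acid
Conditions: NaOAc (4 equiv), AcOH, 60 °C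
Reagents that add atoms: sodium acetate, CC(=O)[O-].[Na+]
Why: Acetate displaces the activated allylic bromide, and direct and allylic (SN2') substitution give the same product.

Step 11
Reactants: 14 C6 alcohol; 16 2-(acetoxymethyl)acrylic acid
Product: 17 (3S,4Z,8Z)-9-[(tert-butyldiphenylsilyloxy)methyl]-11-(tert-butyldimethylsilyloxy)-5-methylundeca-1,4,8-trien-3-yl 2-(acetoxymethyl)acrylate
Conditions: DCC, DMAP (5 mol %), CH2Cl2, 0 °C
Reagents that add atoms: none
Why: Steglich esterification acylates O6 without breaking the C6–O bond, so the configuration is kept, and the low DMAP loading and temperature limit attack of the amine on the allylic acetate.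

Step 12
Reactants: 17 diene ester
Product: 18 (5R)-3-(acetoxymethyl)-5-[(1Z,5Z)-6-[(tert-butyldiphenylsilyloxy)methyl]-8-(tert-butyldimethylsilyloxy)-2-methylocta-1,5-dienyl]furan-2(5H)-one
Conditions: second-generation Grubbs catalyst (10 mol %), CH2Cl2 (5 mM), reflux
Reagents that add atoms: none
Why: Ring-closing metathesis starts at the monosubstituted vinyl group and closes the five-membered ring on the 1,1-disubstituted acrylate, a known route to α-substituted butenolides that should outrun attack on the hindered trisubstituted alkenes and does not touch C6.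

Step 13
Reactants: 18 bis-silyl butenolide
Product: 19 (5R)-3-(acetoxymethyl)-5-[(1Z,5Z)-6-[(tert-butyldiphenylsilyloxy)methyl]-8-hydroxy-2-methylocta-1,5-dienyl]furan-2(5H)-one
Conditions: HF·pyridine, pyridine, THF, 0 °C
Reagents that add atoms: none
Why: Buffered HF·pyridine cleaves a primary TBS ether much faster than a TBDPS ether and is not basic enough to remove the acidic, doubly allylic C6–H of the butenolide.

Step 14
Reactants: 19 C8 alcohol
Product: 20 (3Z,7Z)-8-[(2R)-4-(acetoxymethyl)-5-oxo-2,5-dihydrofuran-2-yl]-3-[(tert-butyldiphenylsilyloxy)methyl]-7-methylocta-3,7-dienal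
Conditions: Dess–Martin periodinane, NaHCO3, CH2Cl2, 0 °C
Reagents that add atoms: none
Why: Bicarbonate-buffered Dess–Martin oxidation is close to neutral, so the β,γ-unsaturated aldehyde should not slip into conjugation if it is used at once.

Step 15
Reactants: 20 aldehyde butenolide
Product: 23 (6R,7R,8R)-14-(tert-butyldiphenylsilyloxy)-8β-hydroxygermacra-1(10),4,11(13)-trien-12,6α-olide (4Z; C1=C10 ring-trans; trans-fused lactone), via samarium ketyl 21 (not isolated), via cyclised samarium enolate 22 (not isolated)
Conditions: SmI2 (2.5 equiv), THF, 0 °C, 20 added by syringe pump (final 1 mM), no proton donor; then air, aq potassium sodium tartrate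
Reagents that add atoms: none
Why: Proposed new method: SmI2 transfers one electron to the C8 aldehyde and the nucleophilic ketyl 21 adds to C7, the β-carbon of the electron-poor butenolide; a second SmI2 reduces the C11 radical to the trivalent samarium enolate 22, which expels the C13 acetate (E1cB) and so creates C11=C13 instead of being protonated. The closest known reactions are samarium ketyl–olefin cyclisations on to unsaturated esters and lactones, shown so far for five- to eight-membered rings, and β-eliminations from samarium enolates; if electron transfer reached the acetoxymethyl butenolide first, the resulting allylsamarium would attack the aldehyde through C7 and give the same skeleton. The ten-membered carbocycle closes in a 10-exo-trig mode (C7=C11 stays outside the new ring), helped by slow addition at high dilution and by the Z C4=C5 alkene, the ring-trans C1=C10 alkene and the planar butenolide, which leave only six freely rotating bonds in the tether. C7 is controlled by C6, because C8 should bond to the butenolide face anti to the C5 branch, the usual sense for γ-substituted butenolides, which gives the trans-lactone. C8 is controlled by tether and metal, because C9 has to lie gauche to C6 for the chain to reach C5 and the samarium-bound oxygen is expected to turn towards the lactone that takes up charge and H8 towards C13, the syn sense also known from ketyl additions to β-substituted unsaturated esters, which gives the 8β-alcohol; this is the least secure element of the step. The step needs chemoselective electron transfer and regioselective attack: the aldehyde is the most easily reduced group of 20, C7 is its only electron-poor alkene carbon (C1=C10 and C4=C5 are unactivated and trisubstituted), and the absence of a proton donor with only a small excess of SmI2 should spare the methylene lactone once it has formed.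

Step 16
Reactants: 23 8β-alcohol
Product: 24 (6R,7R,8R)-14-(tert-butyldiphenylsilyloxy)-8β-isobutyryloxygermacra-1(10),4,11(13)-trien-12,6α-olide
Conditions: (i-PrCO)2O, DMAP (cat.), pyridine, CH2Cl2, 0 °C to rt
Reagents that add atoms: isobutyric anhydride, CC(C)C(=O)OC(=O)C(C)C
Why: DMAP-catalysed acyl transfer leaves the C8–O bond intact, so the 8β configuration is kept, and the mild conditions should not move the lactone from O6 to O8.

Step 17
Reactants: 24 silyl ether
Product: 25 (6R,7R,8R)-14-hydroxy-8β-isobutyryloxygermacra-1(10),4,11(13)-trien-12,6α-olide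
Conditions: HF·pyridine, pyridine, THF, rt
Reagents that add atoms: none
Why: Longer exposure to buffered HF·pyridine cleaves the primary allylic TBDPS ether under non-basic conditions that should spare the methylene lactone, the isobutyrate and the diene.

Step 18
Reactants: 25 allylic alcohol
Product: 26 (1R,6R,7R,8R,10S)-1β,10α-epoxy-14-hydroxy-8β-isobutyryloxygermacra-4Z,11(13)-dien-12,6α-olide (target)
Conditions: Ti(OiPr)4, L-(+)-diisopropyl tartrate, t-BuOOH, 4 Å molecular sieves, CH2Cl2, −20 °C
Reagents that add atoms: tert-butyl hydroperoxide, CC(C)(C)OO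
Why: In the Sharpless asymmetric epoxidation the titanium tartrate binds the C14 hydroxyl, so only C1=C10 reacts, and L-(+)-tartrate delivers oxygen to the face that gives (1R,10S), which is also the outer face of the ring conformer with C14 on the β-side, so reagent and substrate control should agree.

Compound list
1 | methyl bis(2,2,2-trifluoroethyl)phosphonoacetate | COC(=O)CP(=O)(OCC(F)(F)F)OCC(F)(F)F | starting material
2 | tert-butyl(2-iodoethoxy)dimethylsilane | CC(C)(C)[Si](C)(C)OCCI | starting material
3 | methyl 2-[bis(2,2,2-trifluoroethoxy)phosphoryl]-4-(tert-butyldimethylsilyloxy)butanoate (racemic) | COC(=O)C(CCO[Si](C)(C)C(C)(C)C)P(=O)(OCC(F)(F)F)OCC(F)(F)F | intermediate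
4 | neryl acetate, (2Z)-3,7-dimethylocta-2,6-dien-1-yl acetate | CC(C)=CCC/C(C)=C\COC(C)=O | starting material
5 | 6,7-epoxyneryl acetate, (2Z)-5-(3,3-dimethyloxiran-2-yl)-3-methylpent-2-en-1-yl acetate (racemic) | CC(=O)OC/C=C(/C)CCC1OC1(C)C | intermediate
6 | (4Z)-6-acetoxy-4-methylhex-4-enal | CC(=O)OC/C=C(/C)CCC=O | intermediate
7 | methyl (2Z,6Z)-8-acetoxy-2-[2-(tert-butyldimethylsilyloxy)ethyl]-6-methylocta-2,6-dienoate | COC(=O)/C(CCO[Si](C)(C)C(C)(C)C)=C\CC/C(C)=C\COC(C)=O | intermediate
8 | methyl (2Z,6Z)-2-[2-(tert-butyldimethylsilyloxy)ethyl]-8-hydroxy-6-methylocta-2,6-dienoate | COC(=O)/C(CCO[Si](C)(C)C(C)(C)C)=C\CC/C(C)=C\CO | intermediate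
9 | methyl (2Z,6Z)-2-[2-(tert-butyldimethylsilyloxy)ethyl]-6-methyl-8-oxoocta-2,6-dienoate | COC(=O)/C(CCO[Si](C)(C)C(C)(C)C)=C\CC/C(C)=C\C=O | intermediate
10 | vinylmagnesium bromide | C=C[Mg]Br | starting material
11 | divinylzinc | C=C[Zn]C=C | intermediate
12 | methyl (2Z,6Z,8S)-2-[2-(tert-butyldimethylsilyloxy)ethyl]-8-hydroxy-6-methyldeca-2,6,9-trienoate | COC(=O)/C(CCO[Si](C)(C)C(C)(C)C)=C\CC/C(C)=C\[C@@H](O)C=C | intermediate
13 | (2Z,6Z,8S)-2-[2-(tert-butyldimethylsilyloxy)ethyl]-6-methyldeca-2,6,9-triene-1,8-diol | OC/C(CCO[Si](C)(C)C(C)(C)C)=C\CC/C(C)=C\[C@@H](O)C=C | intermediate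
14 | (3S,4Z,8Z)-9-[(tert-butyldiphenylsilyloxy)methyl]-11-(tert-butyldimethylsilyloxy)-5-methylundeca-1,4,8-trien-3-ol | CC(C)(C)[Si](OC/C(CCO[Si](C)(C)C(C)(C)C)=C\CC/C(C)=C\[C@@H](O)C=C)(c1ccccc1)c1ccccc1 | intermediate
15 | 2-(bromomethyl)acrylic acid | C=C(CBr)C(=O)O | starting material
16 | 2-(acetoxymethyl)acrylic acid | C=C(COC(C)=O)C(=O)O | intermediate
17 | 2-(acetoxymethyl)acrylate of 14 (C6 S) | CC(C)(C)[Si](OC/C(CCO[Si](C)(C)C(C)(C)C)=C\CC/C(C)=C\[C@@H](OC(=O)C(=C)COC(C)=O)C=C)(c1ccccc1)c1ccccc1 | intermediate
18 | (5R)-3-(acetoxymethyl)-5-[(1Z,5Z)-6-[(tert-butyldiphenylsilyloxy)methyl]-8-(tert-butyldimethylsilyloxy)-2-methylocta-1,5-dienyl]furan-2(5H)-one | CC(C)(C)[Si](OC/C(CCO[Si](C)(C)C(C)(C)C)=C\CC/C(C)=C\[C@H]1OC(=O)C(COC(C)=O)=C1)(c1ccccc1)c1ccccc1 | intermediate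
19 | (5R)-3-(acetoxymethyl)-5-[(1Z,5Z)-6-[(tert-butyldiphenylsilyloxy)methyl]-8-hydroxy-2-methylocta-1,5-dienyl]furan-2(5H)-one | CC(C)(C)[Si](OC/C(CCO)=C\CC/C(C)=C\[C@H]1OC(=O)C(COC(C)=O)=C1)(c1ccccc1)c1ccccc1 | intermediate
20 | (3Z,7Z)-8-[(2R)-4-(acetoxymethyl)-5-oxo-2,5-dihydrofuran-2-yl]-3-[(tert-butyldiphenylsilyloxy)methyl]-7-methylocta-3,7-dienal | CC(C)(C)[Si](OC/C(CC=O)=C\CC/C(C)=C\[C@H]1OC(=O)C(COC(C)=O)=C1)(c1ccccc1)c1ccccc1 | intermediate
21 | samarium ketyl of 20 (radical at C8, O8–SmI2) | CC(C)(C)[Si](OC/C(C[CH]O[Sm](I)I)=C\CC/C(C)=C\[C@H]1OC(=O)C(COC(C)=O)=C1)(c1ccccc1)c1ccccc1 | intermediate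
22 | cyclised trivalent samarium enolate (C7–C8 formed, C11=C12 ketene acetal, C13 acetate still in place) | CC(=O)OCC1=C(O[Sm](I)I)O[C@@H]2/C=C(/C)CC/C=C(\CO[Si](c3ccccc3)(c3ccccc3)C(C)(C)C)C[C@@H](O[Sm](I)I)[C@@H]12 | intermediate
23 | (6R,7R,8R)-14-(tert-butyldiphenylsilyloxy)-8β-hydroxygermacra-1(10),4,11(13)-trien-12,6α-olide | C=C1C(=O)O[C@@H]2/C=C(/C)CC/C=C(\CO[Si](c3ccccc3)(c3ccccc3)C(C)(C)C)C[C@@H](O)[C@@H]12 | intermediate
24 | (6R,7R,8R)-14-(tert-butyldiphenylsilyloxy)-8β-isobutyryloxygermacra-1(10),4,11(13)-trien-12,6α-olide | C=C1C(=O)O[C@@H]2/C=C(/C)CC/C=C(\CO[Si](c3ccccc3)(c3ccccc3)C(C)(C)C)C[C@@H](OC(=O)C(C)C)[C@@H]12 | intermediate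
25 | (6R,7R,8R)-14-hydroxy-8β-isobutyryloxygermacra-1(10),4,11(13)-trien-12,6α-olide | C=C1C(=O)O[C@@H]2/C=C(/C)CC/C=C(\CO)C[C@@H](OC(=O)C(C)C)[C@@H]12 | intermediate
26 | (1R,6R,7R,8R,10S)-1β,10α-epoxy-14-hydroxy-8β-isobutyryloxygermacra-4Z,11(13)-dien-12,6α-olide | C=C1C(=O)O[C@@H]2/C=C(/C)CC[C@H]3O[C@]3(CO)C[C@@H](OC(=O)C(C)C)[C@@H]12 | target

Total steps: 18. Longest linear sequence: 16 (steps 2–9 and 11–18, from neryl acetate).

Steps most likely to fail

Step 15 (new method). Ring closure may be slower than further reduction of the ketyl or pinacol coupling. Electron transfer to the butenolide may cleave the C13–O bond or the doubly allylic C6–O bond. Facial selection at C8 may be poor or reversed.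

The fallback is polar and uses known chemistry: an allylchromium ring closure of the Nozaki–Hiyama–Kishi type followed by Mitsunobu inversion. It sets out from 14 and comes back at 24. Alcohol 14 is esterified with 15 (DCC, CH2Cl2) to the 2-(bromomethyl)acrylate F1. Ring-closing metathesis gives the 3-(bromomethyl)butenolide F2, buffered HF·pyridine frees the C8 alcohol F3, and Dess–Martin oxidation gives the bromo aldehyde F4. CrCl2 in THF at high dilution converts the allylic bromide into an allyl derivative of trivalent chromium that attacks the aldehyde through its γ-carbon C7. This reaction is known for 3-(bromomethyl)butenolides with aldehydes and, as a ring closure, for ten-membered carbocycles. The chair transition state with C6 and C9 equatorial should give the anti product, the 8α-alcohol F5. Mitsunobu esterification of F5 with isobutyric acid (PPh3, DIAD, toluene) inverts C8 and returns to 24. The same last operation would rescue material from step 15 if the samarium closure favoured the 8α-alcohol F5.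

Step 12. Closure on the hindered, electron-poor 1,1-disubstituted alkene may be slow, so that dimerisation at the vinyl group or closure on to C1=C10 (a seven-membered ring) competes.

The fallback closes the ring first and adds C13 afterwards. It sets out from 14 and comes back at 18. Acryloyl chloride and i-Pr2NEt give the acrylate F6, whose monosubstituted acceptor should close much faster in the metathesis to the unsubstituted butenolide F7. A phosphine-catalysed Morita–Baylis–Hillman reaction with aqueous formaldehyde (Bu3P, THF), kept close to neutral to spare C6–H, gives the 3-(hydroxymethyl)butenolide F8. Acetylation (Ac2O, pyridine) then gives 18.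

Step 7. Uncatalysed addition promoted by residual magnesium salts, or Z-to-E isomerisation of the enal, would erode the enantiomeric purity at C6, the only purchased stereochemical information, as well as the alkene geometry.

The fallback replaces vinyl transfer by alkyne transfer. It sets out from 9 and comes back at 12. A Me2Zn/ProPhenol-catalysed addition of trimethylsilylacetylene, a reaction well suited to unsaturated aldehydes (ligand antipode chosen for Si-face attack), gives the silyl propargylic alcohol F9. K2CO3 in MeOH gives the terminal alkyne F10. Semihydrogenation (H2, Pd/CaCO3 poisoned with Pb(OAc)2, quinoline) then gives 12.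

Further compounds
F1 | step 15 | 2-(bromomethyl)acrylate of 14 (C6 S) | CC(C)(C)[Si](OC/C(CCO[Si](C)(C)C(C)(C)C)=C\CC/C(C)=C\[C@@H](OC(=O)C(=C)CBr)C=C)(c1ccccc1)c1ccccc1
F2 | step 15 | (5R)-3-(bromomethyl)-5-[(1Z,5Z)-6-[(tert-butyldiphenylsilyloxy)methyl]-8-(tert-butyldimethylsilyloxy)-2-methylocta-1,5-dienyl]furan-2(5H)-one | CC(C)(C)[Si](OC/C(CCO[Si](C)(C)C(C)(C)C)=C\CC/C(C)=C\[C@H]1OC(=O)C(CBr)=C1)(c1ccccc1)c1ccccc1
F3 | step 15 | (5R)-3-(bromomethyl)-5-[(1Z,5Z)-6-[(tert-butyldiphenylsilyloxy)methyl]-8-hydroxy-2-methylocta-1,5-dienyl]furan-2(5H)-one | CC(C)(C)[Si](OC/C(CCO)=C\CC/C(C)=C\[C@H]1OC(=O)C(CBr)=C1)(c1ccccc1)c1ccccc1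
F4 | step 15 | (3Z,7Z)-8-[(2R)-4-(bromomethyl)-5-oxo-2,5-dihydrofuran-2-yl]-3-[(tert-butyldiphenylsilyloxy)methyl]-7-methylocta-3,7-dienal | CC(C)(C)[Si](OC/C(CC=O)=C\CC/C(C)=C\[C@H]1OC(=O)C(CBr)=C1)(c1ccccc1)c1ccccc1
F5 | step 15 | (6R,7R,8S)-14-(tert-butyldiphenylsilyloxy)-8α-hydroxygermacra-1(10),4,11(13)-trien-12,6α-olide | C=C1C(=O)O[C@@H]2/C=C(/C)CC/C=C(\CO[Si](c3ccccc3)(c3ccccc3)C(C)(C)C)C[C@H](O)[C@@H]12
F6 | step 12 | acrylate of 14 (C6 S) | CC(C)(C)[Si](OC/C(CCO[Si](C)(C)C(C)(C)C)=C\CC/C(C)=C\[C@@H](OC(=O)C=C)C=C)(c1ccccc1)c1ccccc1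
F7 | step 12 | (5S)-5-[(1Z,5Z)-6-[(tert-butyldiphenylsilyloxy)methyl]-8-(tert-butyldimethylsilyloxy)-2-methylocta-1,5-dienyl]furan-2(5H)-one | CC(C)(C)[Si](OC/C(CCO[Si](C)(C)C(C)(C)C)=C\CC/C(C)=C\[C@H]1OC(=O)C=C1)(c1ccccc1)c1ccccc1
F8 | step 12 | (5R)-3-(hydroxymethyl)-5-[(1Z,5Z)-6-[(tert-butyldiphenylsilyloxy)methyl]-8-(tert-butyldimethylsilyloxy)-2-methylocta-1,5-dienyl]furan-2(5H)-one | CC(C)(C)[Si](OC/C(CCO[Si](C)(C)C(C)(C)C)=C\CC/C(C)=C\[C@H]1OC(=O)C(CO)=C1)(c1ccccc1)c1ccccc1
F9 | step 7 | methyl (2Z,6Z,8R)-2-[2-(tert-butyldimethylsilyloxy)ethyl]-8-hydroxy-6-methyl-10-(trimethylsilyl)deca-2,6-dien-9-ynoate | COC(=O)/C(CCO[Si](C)(C)C(C)(C)C)=C\CC/C(C)=C\[C@@H](O)C#C[Si](C)(C)C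
F10 | step 7 | methyl (2Z,6Z,8R)-2-[2-(tert-butyldimethylsilyloxy)ethyl]-8-hydroxy-6-methyldeca-2,6-dien-9-ynoate | COC(=O)/C(CCO[Si](C)(C)C(C)(C)C)=C\CC/C(C)=C\[C@@H](O)C#C
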